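## Retrosynthetic overview
1. Target ⇒ syn-epoxyquinol acid. The C6–O bond of an α-keto epoxide is cleaved reductively, and kinetic protonation anti to C5–O sets C6.
2. syn-Epoxyquinol ⇒ epoxyquinone (C4 ketone reduced anti to the oxirane) ⇒ free, unprotected, fully substituted quinone by one enantioselective nucleophilic epoxidation. This single oxirane controls all three ring stereocentres.
3. Quinone ⇒ 2,3,6-trisubstituted phenol by aerobic para-oxidation. The order arene → quinone → epoxyquinone → epoxyquinol → ketol is the one presumed for the ambuic/pestallic acids.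
4. Phenol ⇒ Suzuki union of an (R)-acetoxyheptenylboronate (from (R)-propylene oxide) with a bromophenol. The bromophenol's C5 acid chain comes from O-allylation/Claisen ortho to OH ("prenylation") and cross-metathesis.
5. Rings: the carbocycle is carried through from the arene. The only ring formed is the oxirane (step 8), and it is opened again in the last step.

Ring numbering in the text: C1 ketone, C2 alkenyl carbon, C3 CH2OH carbon, C4 and C5 carbinols, C6 carbon with the acid chain. The target is 4R,5S,6R,6'R, with the three ring substituents all cis.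

For quinone 15, one calibration run settles the choice of tartrate enantiomer. Assumption for the fallback on monoketal F1: diisopropyl L-tartrate is taken to deliver the peroxide oxygen to the face that gives the (1R,6S)-epoxide. If the sense is the reverse, the D-ester is used and nothing else changes.

## Route

Step 1
Reactants: 1 (R)-2-methyloxirane; 2 but-3-en-1-ylmagnesium bromide
Product: 4 (R)-hept-6-en-2-yl acetate, via bromomagnesium (R)-hept-6-en-2-olate 3 (not isolated)
Conditions: CuI (10 mol %), THF, −30 to 0 °C; then Ac2O, DMAP (5 mol %), 0 °C to rt; H2O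
Reagents that add atoms: acetic anhydride, CC(=O)OC(C)=O
Why: Copper-catalysed Grignard opening of the epoxide (SN2 at the CH2 carbon) does not touch the C–O stereocentre, so the R configuration of 1 is carried into 3, whose alkoxide is O-acetylated in the same flask.

Step 2
Reactants: 4 (R)-hept-6-en-2-yl acetate; 5 4,4,5,5-tetramethyl-2-vinyl-1,3,2-dioxaborolane
Product: 6 (R,E)-7-(4,4,5,5-tetramethyl-1,3,2-dioxaborolan-2-yl)hept-6-en-2-yl acetate
Conditions: second-generation Hoveyda–Grubbs catalyst (3 mol %), CH2Cl2, 40 °C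
Reagents that add atoms: none
Why: Olefin cross-metathesis of a terminal alkene with the slowly homodimerising vinylboronate gives the cross product, the bulky boryl group enforces E geometry, and the remote acetate stereocentre is untouched.

Step 3
Reactants: 7 2-bromo-3-hydroxybenzaldehyde; 8 allyl bromide
Product: 9 3-(allyloxy)-2-bromobenzaldehyde
Conditions: K2CO3, DMF, rt
Reagents that add atoms: none
Why: Williamson ether synthesis, in which the acidic phenol is the only nucleophilic site and allyl bromide is a fast SN2 partner.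

Step 4
Reactants: 9 3-(allyloxy)-2-bromobenzaldehyde
Product: 10 4-allyl-2-bromo-3-hydroxybenzaldehyde
Conditions: PhNEt2, 200 °C, sealed tube
Reagents that add atoms: none
Why: Aromatic Claisen rearrangement, in which one ortho position is blocked by bromine so the [3,3] shift can end only at C4, and rearomatisation gives the ortho-allylphenol.

Step 5
Reactants: 10 4-allyl-2-bromo-3-hydroxybenzaldehyde; 11 tert-butyl methacrylate
Product: 12 tert-butyl (E)-4-(3-bromo-4-formyl-2-hydroxyphenyl)-2-methylbut-2-enoate
Conditions: second-generation Hoveyda–Grubbs catalyst (5 mol %), 1,4-benzoquinone (10 mol %), 11 (8 equiv), CH2Cl2, 45 °C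
Reagents that add atoms: none
Why: Olefin cross-metathesis of a reactive allylarene with a 1,1-disubstituted acrylate that does not homodimerise gives the trisubstituted enoate with the ester trans to the chain (E, thermodynamic), and benzoquinone suppresses allyl-to-propenyl isomerisation.

Step 6
Reactants: 12 tert-butyl (E)-4-(3-bromo-4-formyl-2-hydroxyphenyl)-2-methylbut-2-enoate; 6 (R,E)-7-(4,4,5,5-tetramethyl-1,3,2-dioxaborolan-2-yl)hept-6-en-2-yl acetate
Product: 14 tert-butyl (E)-4-{3-[(1E,6R)-6-acetoxyhept-1-enyl]-2-hydroxy-4-(hydroxymethyl)phenyl}-2-methylbut-2-enoate, via alkenyl benzaldehyde 13 (not isolated)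
Conditions: Pd(OAc)2 (3 mol %), SPhos (6 mol %), K3PO4, THF–H2O 10:1, 45 °C; then NaBH4, MeOH, 0 °C
Reagents that add atoms: none
Why: Suzuki–Miyaura coupling proceeds with retention of the E-alkenyl geometry (SPhos copes with the doubly ortho-substituted bromide and the mild base spares the acetate), and NaBH4 at 0 °C then reduces only the aldehyde, not the enoate or the acetate.

Step 7
Reactants: 14 tert-butyl (E)-4-{3-[(1E,6R)-6-acetoxyhept-1-enyl]-2-hydroxy-4-(hydroxymethyl)phenyl}-2-methylbut-2-enoate
Product: 15 tert-butyl (E)-4-{5-[(1E,6R)-6-acetoxyhept-1-enyl]-4-(hydroxymethyl)-3,6-dioxocyclohexa-1,4-dienyl}-2-methylbut-2-enoate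
Conditions: Co(salen) [N,N'-bis(salicylidene)ethylenediaminocobalt, C16H14CoN2O2] (10 mol %), O2 (1 atm), DMF, rt; used at once
Reagents that add atoms: dioxygen, O=O
Why: Cobalt–salen aerobic phenol oxidation, in which the phenoxyl radical of a 2,3,6-trisubstituted phenol (the classical substrate type) is trapped by oxygen at its only free para carbon and loses water to give the p-quinone, leaving the primary alcohol, esters and alkenes alone.

Step 8
Reactants: 15 tert-butyl (E)-4-{5-[(1E,6R)-6-acetoxyhept-1-enyl]-4-(hydroxymethyl)-3,6-dioxocyclohexa-1,4-dienyl}-2-methylbut-2-enoate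
Product: 16 tert-butyl (E)-4-{(1R,6S)-3-[(1E,6R)-6-acetoxyhept-1-enyl]-4-(hydroxymethyl)-2,5-dioxo-7-oxabicyclo[4.1.0]hept-3-en-1-yl}-2-methylbut-2-enoate
Conditions: Ph3COOH (1.5 equiv), NaN(SiMe3)2 (1.3 equiv), diisopropyl tartrate (1.5 equiv, the enantiomer that furnishes the (1R,6S)-epoxide), 4 Å MS, toluene, −60 °C; AcOH quench
Reagents that add atoms: trityl hydroperoxide, OOC(c1ccccc1)(c1ccccc1)c1ccccc1
Why: Proposed new method: the deprotonated CH2OH group is drawn into the sodium tartrate–trityl peroxide aggregate, which adds peroxide to the only unsubstituted quinone carbon (C5) on one enantiotopic face, and the C6 enolate closes on oxygen with loss of Ph3CO− to set C5 (S) and C6 (R) together as a cis-fused oxirane, while the tetrasubstituted C2=C3 bond, the enoate and the acetate do not react at −60 °C and the tartrate-buffered base is too weak to enolise the side chain; the closest known reaction type is the hydroxyl-directed, tartrate-mediated Weitz–Scheffer epoxidation of quinone monoketals with the same CH2OH/alkyl pattern, extended here to the free quinone.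

Step 9
Reactants: 16 tert-butyl (E)-4-{(1R,6S)-3-[(1E,6R)-6-acetoxyhept-1-enyl]-4-(hydroxymethyl)-2,5-dioxo-7-oxabicyclo[4.1.0]hept-3-en-1-yl}-2-methylbut-2-enoate
Product: 17 tert-butyl (E)-4-{(1R,5R,6R)-3-[(1E,6R)-6-acetoxyhept-1-enyl]-5-hydroxy-4-(hydroxymethyl)-2-oxo-7-oxabicyclo[4.1.0]hept-3-en-1-yl}-2-methylbut-2-enoate
Conditions: Me4NBH(OAc)3, MeCN–AcOH, −30 °C
Reagents that add atoms: none
Why: Saksena–Evans hydroxyl-directed reduction, in which the primary alcohol exchanges onto boron so hydride reaches only the neighbouring C4 carbonyl (the C1 ketone, enoate, acetate and epoxide are inert to triacetoxyborohydride) and attacks antiperiplanar to the C5–O bond on the face opposite the oxirane (Felkin–Anh), giving the 4R alcohol syn to the epoxide.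

Step 10
Reactants: 17 tert-butyl (E)-4-{(1R,5R,6R)-3-[(1E,6R)-6-acetoxyhept-1-enyl]-5-hydroxy-4-(hydroxymethyl)-2-oxo-7-oxabicyclo[4.1.0]hept-3-en-1-yl}-2-methylbut-2-enoate
Product: 18 (E)-4-{(1R,5R,6R)-3-[(1E,6R)-6-acetoxyhept-1-enyl]-5-hydroxy-4-(hydroxymethyl)-2-oxo-7-oxabicyclo[4.1.0]hept-3-en-1-yl}-2-methylbut-2-enoic acid
Conditions: TFA–CH2Cl2 1:4, 0 °C; evaporate with toluene, then MeOH
Reagents that add atoms: none
Why: Acidolysis of the tert-butyl ester by the E1 path (tert-butyl cation to isobutene) needs neither base nor nucleophile, so the acetate, the electron-poor keto epoxide and the non-ionisable alcohols on the enone survive and no stereocentre is touched, and it is placed here because the final ketol would dehydrate and aromatise in acid.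

Step 11
Reactants: 18 (E)-4-{(1R,5R,6R)-3-[(1E,6R)-6-acetoxyhept-1-enyl]-5-hydroxy-4-(hydroxymethyl)-2-oxo-7-oxabicyclo[4.1.0]hept-3-en-1-yl}-2-methylbut-2-enoic acid
Product: 20 pestallic acid J, via samarium dienolate 19 (not isolated)
Conditions: SmI2 (2.5 equiv), THF–MeOH, −90 °C, 10 min; pH 7 buffer
Reagents that add atoms: none
Why: Samarium diiodide reduction of an α,β-epoxy ketone, in which two single-electron transfers to the C1 carbonyl break only the C6–O bond (C5–O is untouched and its descriptor changes from R to S by priority alone), and the trivalent samarium enolate 19, whose upper face carries the C5 samarium alkoxide and the C4 hydroxyl, is protonated kinetically from the open lower face (Zimmerman-type kinetic protonation), placing the side chain cis to both hydroxyls (6R) at a temperature where epimerisation, β-elimination and enoate reduction do not occur.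

## Compound list
1 | (R)-2-methyloxirane | C[C@@H]1CO1 | starting material
2 | but-3-en-1-ylmagnesium bromide | C=CCC[Mg]Br | starting material
3 | bromomagnesium (R)-hept-6-en-2-olate | Br[Mg]O[C@H](C)CCCC=C | intermediate
4 | (R)-hept-6-en-2-yl acetate | CC(=O)O[C@H](C)CCCC=C | intermediate
5 | 4,4,5,5-tetramethyl-2-vinyl-1,3,2-dioxaborolane | C=CB1OC(C)(C)C(C)(C)O1 | starting material
6 | (R,E)-7-(4,4,5,5-tetramethyl-1,3,2-dioxaborolan-2-yl)hept-6-en-2-yl acetate | CC(=O)O[C@H](C)CCC/C=C/B1OC(C)(C)C(C)(C)O1 | intermediate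
7 | 2-bromo-3-hydroxybenzaldehyde | O=Cc1cccc(O)c1Br | starting material
8 | allyl bromide | C=CCBr | starting material
9 | 3-(allyloxy)-2-bromobenzaldehyde | O=Cc1cccc(OCC=C)c1Br | intermediate
10 | 4-allyl-2-bromo-3-hydroxybenzaldehyde | O=Cc1ccc(CC=C)c(O)c1Br | intermediate
11 | tert-butyl methacrylate | C=C(C)C(=O)OC(C)(C)C | starting material
12 | tert-butyl (E)-4-(3-bromo-4-formyl-2-hydroxyphenyl)-2-methylbut-2-enoate | O=Cc1ccc(C/C=C(\C)C(=O)OC(C)(C)C)c(O)c1Br | intermediate
13 | tert-butyl (E)-4-{3-[(1E,6R)-6-acetoxyhept-1-enyl]-4-formyl-2-hydroxyphenyl}-2-methylbut-2-enoate | CC(=O)O[C@H](C)CCC/C=C/c1c(C=O)ccc(C/C=C(\C)C(=O)OC(C)(C)C)c1O | intermediate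
14 | tert-butyl (E)-4-{3-[(1E,6R)-6-acetoxyhept-1-enyl]-2-hydroxy-4-(hydroxymethyl)phenyl}-2-methylbut-2-enoate | CC(=O)O[C@H](C)CCC/C=C/c1c(CO)ccc(C/C=C(\C)C(=O)OC(C)(C)C)c1O | intermediate
15 | quinone: tert-butyl (E)-4-{5-[(1E,6R)-6-acetoxyhept-1-enyl]-4-(hydroxymethyl)-3,6-dioxocyclohexa-1,4-dienyl}-2-methylbut-2-enoate | CC(=O)O[C@H](C)CCC/C=C/C1=C(CO)C(=O)C=C(C/C=C(\C)C(=O)OC(C)(C)C)C1=O | intermediate
16 | (1R,6S)-epoxyquinone tert-butyl ester (7-oxabicyclo[4.1.0]hept-3-ene-2,5-dione; acid chain on C1, alkenyl on C3, CH2OH on C4) | CC(=O)O[C@H](C)CCC/C=C/C1=C(CO)C(=O)[C@H]2O[C@@]2(C/C=C(\C)C(=O)OC(C)(C)C)C1=O | intermediate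
17 | (1R,5R,6R)-syn-epoxyquinol tert-butyl ester (5-OH on the same face as the oxirane) | CC(=O)O[C@H](C)CCC/C=C/C1=C(CO)[C@@H](O)[C@H]2O[C@@]2(C/C=C(\C)C(=O)OC(C)(C)C)C1=O | intermediate
18 | (1R,5R,6R)-syn-epoxyquinol acid | CC(=O)O[C@H](C)CCC/C=C/C1=C(CO)[C@@H](O)[C@H]2O[C@@]2(C/C=C(\C)C(=O)O)C1=O | intermediate
19 | samarium dienolate (C1 enolate and C5 alkoxide each bound to SmI2; C6 planar) | CC(=O)O[C@H](C)CCC/C=C/C1=C(CO)[C@@H](O)[C@@H](O[Sm](I)I)C(C/C=C(\C)C(=O)O)=C1O[Sm](I)I | intermediate
20 | pestallic acid J: (E)-4-{(1R,5R,6S)-3-[(1E,6R)-6-acetoxyhept-1-enyl]-5,6-dihydroxy-4-(hydroxymethyl)-2-oxocyclohex-3-en-1-yl}-2-methylbut-2-enoic acid | CC(=O)O[C@H](C)CCC/C=C/C1=C(CO)[C@@H](O)[C@@H](O)[C@@H](C/C=C(\C)C(=O)O)C1=O | target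

## Step count and risks
Total step count: 11 (steps 1 and 6 are one-pot, two-operation steps).
Longest linear sequence: 9 (steps 3 to 11, from 7).

**Epoxidation of the free quinone (step 8).**
- Risk: the basic peroxide medium may degrade 15 by side-chain enolisation or 1,6-addition. The degree of facial selectivity known for monoketals may also fail to carry over.
- Fallback: it sets out from phenol 14 and bypasses 15. PhI(OAc)2 (2.2 equiv) in MeOH at 0 °C gives the C4 dimethyl monoketal of the quinone F1.
- The tartrate/Ph3COOH epoxidation is then run with diisopropyl L-tartrate on this less electrophilic, base-tolerant dienone to give the epoxy monoketal F2.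
- Ketal hydrolysis (montmorillonite K10, wet CH2Cl2) comes back to the route at 16. This costs one extra step.

**Reduction of the C4 ketone (step 9).**
- Risk: boron-bound hydride might arrive on the oxirane face, giving the anti alcohol, or the C1 ketone might compete.
- Fallback: it sets out from 16 and swaps substrate control for enzyme control. TFA–CH2Cl2 first gives the epoxyquinone acid F3.
- The water-soluble carboxylate of F3 is reduced at pH 7 with a commercial NADPH-dependent ketoreductase (glucose/glucose dehydrogenase recycling). The panel member that gives the 4R alcohol is chosen.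
- This comes back to the route at 18 with the same step count.

**Reductive opening (step 11).**
- Risk: a proton may be delivered from the hydroxyl-bearing face, either by samarium-bound MeOH or by the C4–OH, to give the C6 epimer. Excess SmI2 may also cleave the γ-oxygen substituents.
- Fallback: it sets out from 18 and removes all internal proton donors. N,O-bis(trimethylsilyl)acetamide in THF gives the tris(trimethylsilyl) epoxyquinol F4.
- SmI2 in THF at −78 °C without protic cosolvent gives a persistent enolate. It is protonated from outside by the bulky 2,6-di-tert-butyl-4-methylphenol to give the tris(trimethylsilyl) ketol F5.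
- Citric acid in MeOH at 0 °C removes the silyl groups and comes back to the route at 20.

## Further compounds
F1 | step 8 | C4 dimethyl monoketal of quinone 15 (4,4-dimethoxycyclohexa-2,5-dienone with the C1 ketone kept) | CC(=O)O[C@H](C)CCC/C=C/C1=C(CO)C(OC)(OC)C=C(C/C=C(\C)C(=O)OC(C)(C)C)C1=O
F2 | step 8 | (1R,6S)-epoxy monoketal (C4 dimethyl ketal of 16) | CC(=O)O[C@H](C)CCC/C=C/C1=C(CO)C(OC)(OC)[C@H]2O[C@@]2(C/C=C(\C)C(=O)OC(C)(C)C)C1=O
F3 | step 9 | (1R,6S)-epoxyquinone acid (free acid of 16) | CC(=O)O[C@H](C)CCC/C=C/C1=C(CO)C(=O)[C@H]2O[C@@]2(C/C=C(\C)C(=O)O)C1=O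
F4 | step 11 | tris(trimethylsilyl) epoxyquinol (CH2OTMS, C4-OTMS and CO2TMS derivative of 18) | CC(=O)O[C@H](C)CCC/C=C/C1=C(CO[Si](C)(C)C)[C@@H](O[Si](C)(C)C)[C@H]2O[C@@]2(C/C=C(\C)C(=O)O[Si](C)(C)C)C1=O
F5 | step 11 | tris(trimethylsilyl) ketol (CH2OTMS, C4-OTMS and CO2TMS derivative of 20, free C5-OH) | CC(=O)O[C@H](C)CCC/C=C/C1=C(CO[Si](C)(C)C)[C@@H](O[Si](C)(C)C)[C@@H](O)[C@@H](C/C=C(\C)C(=O)O[Si](C)(C)C)C1=O
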